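**Retrosynthetic overview**

1. Numbering (elemane): the carbocycle is C5–C10. C10 is quaternary (CH3 = C14, vinyl = C1=C2); C9 carries OH; the γ-lactone is C8–O–C12(=O)–C11(=C13)–C7; C6 carries the angelate; C5 carries C4(=C15)–C3HO. β is the face of the C10 methyl.
2. Feature used: both ring carbinols are homoallylic to an exocyclic alkene (O–C6–C5–C4=C15 and O–C9–C10–C1=C2). Cutting C5–C6 and C9–C10 as carbonyl-ene/allylation retrons reduces the cyclohexane to a 1,4-dialdehyde (C6, C9) on the trans-lactone (C7, C8) plus a two-carbon linchpin C5–C10. That linchpin is the central σ-bond of a (Z)-2,4-dienyl bromide (C2–C1=C10–C5=C4), whose two double bonds move outwards to become the vinyl and isopropenyl groups.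
3. Ring order: lactone first (butenolide 7; radical acetal addition sets C7/C8 trans). Then C9–C10 by γ-selective dienylchromium addition (C9, quaternary C10, vinyl). The carbocycle is closed last at C5–C6 by an intramolecular carbonyl-ene reaction that also creates C5, C6 and the isopropenyl group.
4. Endgame: C6 is inverted via the ketone and a bulky hydride, then angeloylation, α-methylenation (C13), allylic oxidation of the isopropenyl methyl (C3) to the aldehyde, and desilylation.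

Key step: step 8

Remark: (5R)-5-(hydroxymethyl)furan-2(5H)-one (7) is taken as a purchasable chiral-pool lactone (the enantiomer of the common (S)-form; otherwise two steps from (S)-glyceraldehyde acetonide).

**Route**

Step 1
Reactants: 1 but-2-yn-1-ol
Product: 3 (2Z)-3-iodobut-2-en-1-ol, via cyclic alkenylalanate 2 (not isolated)
Conditions: Red-Al [NaAlH2(OCH2CH2OMe)2], THF, 0 °C to rt; then I2, THF, −78 °C
Reagents that add atoms: iodine, II
Why: Hydroxyl-directed trans-hydroalumination of the propargylic alcohol places aluminium on C3 in a five-membered alanate, and iodinolysis with retention should give the vinyl iodide with iodine cis to CH2OH.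

Step 2
Reactants: 3 (2Z)-3-iodobut-2-en-1-ol; 4 4,4,5,5-tetramethyl-2-(2-methylprop-1-en-1-yl)-1,3,2-dioxaborolane
Product: 5 (2Z)-3,5-dimethylhexa-2,4-dien-1-ol
Conditions: Pd(PPh3)4 (5 mol%), K2CO3, THF/H2O, 50 °C
Reagents that add atoms: none
Why: Suzuki–Miyaura coupling proceeds with retention at both alkenyl partners, so the 2-methylprop-1-enyl group (C5=C4) should end cis to CH2OH (C2).

Step 3
Reactants: 5 (2Z)-3,5-dimethylhexa-2,4-dien-1-ol
Product: 6 (2Z)-1-bromo-3,5-dimethylhexa-2,4-diene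
Conditions: CBr4, PPh3, CH2Cl2, −20 °C; used crude
Reagents that add atoms: carbon tetrabromide, BrC(Br)(Br)Br
Why: Appel bromination converts the primary allylic alcohol by SN2 at low temperature and should leave the Z-trisubstituted double bond intact.

Step 4
Reactants: 7 (5R)-5-(hydroxymethyl)furan-2(5H)-one
Product: 8 (4R,5R)-4-(1,3-dioxolan-2-yl)-5-(hydroxymethyl)oxolan-2-one
Conditions: 1,3-dioxolane (solvent), benzophenone (10 mol%), hν (350 nm), rt
Reagents that add atoms: 1,3-dioxolane, C1COCO1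
Why: Photosensitised radical conjugate addition (Giese type) of the nucleophilic 1,3-dioxolan-2-yl radical to the butenolide β-carbon should occur anti to the hydroxymethyl group, which sets the trans C7/C8 relationship and installs C6 as a masked aldehyde.

Step 5
Reactants: 8 (4R,5R)-4-(1,3-dioxolan-2-yl)-5-(hydroxymethyl)oxolan-2-one
Product: 9 (2R,3R)-3-(1,3-dioxolan-2-yl)-5-oxooxolane-2-carbaldehyde
Conditions: Dess–Martin periodinane, CH2Cl2, 0 °C to rt; used directly
Reagents that add atoms: none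
Why: Dess–Martin oxidation of the primary alcohol is mild enough to leave the acetal and the epimerisable α-acyloxy aldehyde centre (C8) untouched.

Step 6
Reactants: 9 (2R,3R)-3-(1,3-dioxolan-2-yl)-5-oxooxolane-2-carbaldehyde; 6 (2Z)-1-bromo-3,5-dimethylhexa-2,4-diene
Product: 11 (4R,5R)-4-(1,3-dioxolan-2-yl)-5-[(1S,2S)-2-ethenyl-1-hydroxy-2,4-dimethylpent-3-en-1-yl]oxolan-2-one, via dienylchromium 10 (not isolated)
Conditions: CrCl2 (4 equiv), THF, 0 °C to rt; then H2O
Reagents that add atoms: none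
Why: In this Nozaki–Hiyama–Kishi allylation the dienylchromium(III) reagent (γ,γ-disubstituted, so its Z-geometry should equilibrate only slowly) adds through its γ-carbon C10 in a chair Zimmerman–Traxler transition state (aldehyde residue and C10 methyl equatorial, 2-methylprop-1-enyl axial) with Felkin–Anh approach anti to the lactone C8–O bond, which should give the (9S,10S) alcohol and unveil the vinyl group by allylic transposition.

Step 7
Reactants: 11 (4R,5R)-4-(1,3-dioxolan-2-yl)-5-[(1S,2S)-2-ethenyl-1-hydroxy-2,4-dimethylpent-3-en-1-yl]oxolan-2-one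
Product: 13 (2R,3R)-2-[(1S,2S)-2-ethenyl-2,4-dimethyl-1-[(triethylsilyl)oxy]pent-3-en-1-yl]-5-oxooxolane-3-carbaldehyde, via silyl ether acetal 12 (not isolated)
Conditions: Et3SiOTf (3.5 equiv), 2,4,6-collidine (5 equiv), CH2Cl2, 0 °C; then H2O, rt
Reagents that add atoms: triethylsilyl trifluoromethanesulfonate, CC[Si](CC)(CC)OS(=O)(=O)C(F)(F)F; water, O
Why: Silylation of the C9 hydroxyl followed by silyl triflate/collidine cleavage of the aldehyde-derived dioxolane and aqueous hydrolysis is a non-acidic acetal deprotection that should spare the lactone, both alkenes and the new silyl ether.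

Step 8
Reactants: 13 (2R,3R)-2-[(1S,2S)-2-ethenyl-2,4-dimethyl-1-[(triethylsilyl)oxy]pent-3-en-1-yl]-5-oxooxolane-3-carbaldehyde
Product: 14 (3aS,4R,5S,6S,7S,7aR)-6-ethenyl-4-hydroxy-6-methyl-5-(prop-1-en-2-yl)-7-[(triethylsilyl)oxy]hexahydro-1-benzofuran-2(3H)-one
Conditions: Me2AlCl (1.5 equiv), CH2Cl2, −78 to −20 °C
Reagents that add atoms: none
Why: Me2AlCl activates the C6 aldehyde, which is attacked by C5 of the 2-methylprop-1-enyl arm in a concerted, asynchronous carbonyl-ene reaction with transfer of an allylic methyl hydrogen to O6, so that C4=C5 is transposed to C4=C15 (isopropenyl). The closest known reaction type is the Lewis-acid-promoted Type I intramolecular carbonyl-ene cyclisation of citronellal to isopulegol. The cyclohexane ring C5–C10 is closed by six-membered bond formation between C5 and C6, exocyclic to both π-bonds, and trans-fused to the lactone, whose C7 and C8 bonds stay diequatorial. C5 is controlled by the chair transition state in which the alkene arm is equatorial, away from the axial C9 silyloxy group, and C6 by the same chair, in which the complexed carbonyl oxygen is equatorial to avoid the 1,3-diaxial C10 methyl, so the 5β-isopropenyl-6α-ol should result. The step needs attack at C5 and not C4, which the six- versus seven-membered ring and the tertiary cationic character at C4 secure, and no participation of the C10 vinyl group, which has no allylic hydrogen and would develop a primary cation.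

Step 9
Reactants: 14 (3aS,4R,5S,6S,7S,7aR)-6-ethenyl-4-hydroxy-6-methyl-5-(prop-1-en-2-yl)-7-[(triethylsilyl)oxy]hexahydro-1-benzofuran-2(3H)-one
Product: 15 (3aR,5S,6S,7S,7aR)-6-ethenyl-6-methyl-5-(prop-1-en-2-yl)-7-[(triethylsilyl)oxy]tetrahydro-1-benzofuran-2,4(3H,5H)-dione
Conditions: Dess–Martin periodinane, CH2Cl2, rt
Reagents that add atoms: none
Why: Dess–Martin oxidation gives the C6 ketone without base, so the β,γ-unsaturated ketone should not move into conjugation and C5 and C7 should not epimerise.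

Step 10
Reactants: 15 (3aR,5S,6S,7S,7aR)-6-ethenyl-6-methyl-5-(prop-1-en-2-yl)-7-[(triethylsilyl)oxy]tetrahydro-1-benzofuran-2,4(3H,5H)-dione
Product: 16 (3aS,4S,5S,6S,7S,7aR)-6-ethenyl-4-hydroxy-6-methyl-5-(prop-1-en-2-yl)-7-[(triethylsilyl)oxy]hexahydro-1-benzofuran-2(3H)-one
Conditions: L-Selectride (1.3 equiv), THF, −78 °C; then H2O
Reagents that add atoms: none
Why: In this bulky-hydride ketone reduction the axial (β-face) trajectory is blocked by the 1,3-diaxial C10 methyl, as in 3,3,5-trimethylcyclohexanone, so hydride should enter equatorially from the α-face and give the axial 6β-alcohol.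

Step 11
Reactants: 16 (3aS,4S,5S,6S,7S,7aR)-6-ethenyl-4-hydroxy-6-methyl-5-(prop-1-en-2-yl)-7-[(triethylsilyl)oxy]hexahydro-1-benzofuran-2(3H)-one; 17 (2Z)-2-methylbut-2-enoic acid (angelic acid)
Product: 18 (3aS,4S,5S,6S,7S,7aR)-6-ethenyl-6-methyl-2-oxo-5-(prop-1-en-2-yl)-7-[(triethylsilyl)oxy]octahydro-1-benzofuran-4-yl (2Z)-2-methylbut-2-enoate
Conditions: 17, 2,4,6-trichlorobenzoyl chloride, Et3N, toluene, rt; then 16, DMAP, toluene, rt to 45 °C
Reagents that add atoms: none
Why: Yamaguchi esterification through the mixed anhydride acylates the hindered axial alcohol with retention at C6 and, kept near room temperature, should not isomerise the (Z)-2-methylbut-2-enoyl group.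

Step 12
Reactants: 18 (3aS,4S,5S,6S,7S,7aR)-6-ethenyl-6-methyl-2-oxo-5-(prop-1-en-2-yl)-7-[(triethylsilyl)oxy]octahydro-1-benzofuran-4-yl (2Z)-2-methylbut-2-enoate
Product: 21 (3aS,4S,5S,6S,7S,7aR)-6-ethenyl-6-methyl-3-methylidene-2-oxo-5-(prop-1-en-2-yl)-7-[(triethylsilyl)oxy]octahydro-1-benzofuran-4-yl (2Z)-2-methylbut-2-enoate, via Mannich base 19 (not isolated), via ammonium iodide 20 (not isolated)
Conditions: LiHMDS (1.2 equiv), THF, −78 °C; Eschenmoser's salt, −78 °C to rt; then MeI, CH2Cl2/MeOH, rt; then aq. NaHCO3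
Reagents that add atoms: N,N-dimethylmethaniminium iodide (Eschenmoser's salt), C=[N+](C)C.[I-]
Why: α-Methylenation by Mannich reaction of the lactone lithium enolate (the lactone α-CH2 is the most acidic site), followed by quaternisation and E1cB loss of trimethylamine, should install C13.

Step 13
Reactants: 21 (3aS,4S,5S,6S,7S,7aR)-6-ethenyl-6-methyl-3-methylidene-2-oxo-5-(prop-1-en-2-yl)-7-[(triethylsilyl)oxy]octahydro-1-benzofuran-4-yl (2Z)-2-methylbut-2-enoate
Product: 23 (3aS,4S,5R,6S,7S,7aR)-6-ethenyl-6-methyl-3-methylidene-2-oxo-5-(3-oxoprop-1-en-2-yl)-7-[(triethylsilyl)oxy]octahydro-1-benzofuran-4-yl (2Z)-2-methylbut-2-enoate, via allylic alcohol 22 (not isolated)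
Conditions: SeO2 (0.5 equiv), t-BuOOH (3 equiv), CH2Cl2, rt; filter; then MnO2, CH2Cl2, rt
Reagents that add atoms: tert-butyl hydroperoxide, CC(C)(C)OO; selenium dioxide, O=[Se]=O
Why: Selenium dioxide allylic oxidation (ene reaction, then [2,3]-sigmatropic shift) should attack only the electron-rich isopropenyl group at its methyl carbon, and manganese dioxide then oxidises the primary allylic alcohol to the 2-substituted acrolein.

Step 14
Reactants: 23 (3aS,4S,5R,6S,7S,7aR)-6-ethenyl-6-methyl-3-methylidene-2-oxo-5-(3-oxoprop-1-en-2-yl)-7-[(triethylsilyl)oxy]octahydro-1-benzofuran-4-yl (2Z)-2-methylbut-2-enoate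
Product: 24 (3aS,4S,5R,6S,7S,7aR)-6-ethenyl-7-hydroxy-6-methyl-3-methylidene-2-oxo-5-(3-oxoprop-1-en-2-yl)octahydro-1-benzofuran-4-yl (2Z)-2-methylbut-2-enoate (CNP0277836.2)
Conditions: HF·pyridine, THF, 0 °C
Reagents that add atoms: none
Why: Fluoride-mediated cleavage of the triethylsilyl ether should free the C9 hydroxyl without affecting the enal, the α-methylene lactone or the angelate.

**Compound list**

1 | but-2-yn-1-ol | CC#CCO | starting material
2 | sodium 2,2-bis(2-methoxyethoxy)-3-methyl-2,5-dihydro-1,2-oxaluminol-2-uide (cyclic alkenylalanate) | CC1=CCO[Al-]1(OCCOC)OCCOC.[Na+] | intermediate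
3 | (2Z)-3-iodobut-2-en-1-ol | C/C(I)=C/CO | intermediate
4 | 4,4,5,5-tetramethyl-2-(2-methylprop-1-en-1-yl)-1,3,2-dioxaborolane | CC(C)=CB1OC(C)(C)C(C)(C)O1 | starting material
5 | (2Z)-3,5-dimethylhexa-2,4-dien-1-ol | CC(C)=C/C(C)=C\CO | intermediate
6 | (2Z)-1-bromo-3,5-dimethylhexa-2,4-diene | CC(C)=C/C(C)=C\CBr | intermediate
7 | (5R)-5-(hydroxymethyl)furan-2(5H)-one | OC[C@@H]1OC(=O)C=C1 | starting material
8 | (4R,5R)-4-(1,3-dioxolan-2-yl)-5-(hydroxymethyl)oxolan-2-one | OC[C@@H]1OC(=O)C[C@H]1C1OCCO1 | intermediate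
9 | (2R,3R)-3-(1,3-dioxolan-2-yl)-5-oxooxolane-2-carbaldehyde | O=C[C@@H]1OC(=O)C[C@H]1C1OCCO1 | intermediate
10 | dichloro[(2Z)-3,5-dimethylhexa-2,4-dien-1-yl]chromium(III) | CC(C)=C/C(C)=C\C[Cr](Cl)Cl | intermediate
11 | (4R,5R)-4-(1,3-dioxolan-2-yl)-5-[(1S,2S)-2-ethenyl-1-hydroxy-2,4-dimethylpent-3-en-1-yl]oxolan-2-one | C=C[C@](C=C(C)C)(C)[C@H](O)[C@@H]1OC(=O)C[C@H]1C1OCCO1 | intermediate
12 | (4R,5R)-4-(1,3-dioxolan-2-yl)-5-[(1S,2S)-2-ethenyl-2,4-dimethyl-1-[(triethylsilyl)oxy]pent-3-en-1-yl]oxolan-2-one | C=C[C@](C=C(C)C)(C)[C@H](O[Si](CC)(CC)CC)[C@@H]1OC(=O)C[C@H]1C1OCCO1 | intermediate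
13 | (2R,3R)-2-[(1S,2S)-2-ethenyl-2,4-dimethyl-1-[(triethylsilyl)oxy]pent-3-en-1-yl]-5-oxooxolane-3-carbaldehyde | C=C[C@](C=C(C)C)(C)[C@H](O[Si](CC)(CC)CC)[C@@H]1OC(=O)C[C@H]1C=O | intermediate
14 | (3aS,4R,5S,6S,7S,7aR)-6-ethenyl-4-hydroxy-6-methyl-5-(prop-1-en-2-yl)-7-[(triethylsilyl)oxy]hexahydro-1-benzofuran-2(3H)-one | C=C[C@]1(C)[C@H](O[Si](CC)(CC)CC)[C@@H]2OC(=O)C[C@H]2[C@H](O)[C@H]1C(C)=C | intermediate
15 | (3aR,5S,6S,7S,7aR)-6-ethenyl-6-methyl-5-(prop-1-en-2-yl)-7-[(triethylsilyl)oxy]tetrahydro-1-benzofuran-2,4(3H,5H)-dione | C=C[C@]1(C)[C@H](O[Si](CC)(CC)CC)[C@@H]2OC(=O)C[C@H]2C(=O)[C@H]1C(C)=C | intermediate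
16 | (3aS,4S,5S,6S,7S,7aR)-6-ethenyl-4-hydroxy-6-methyl-5-(prop-1-en-2-yl)-7-[(triethylsilyl)oxy]hexahydro-1-benzofuran-2(3H)-one | C=C[C@]1(C)[C@H](O[Si](CC)(CC)CC)[C@@H]2OC(=O)C[C@H]2[C@@H](O)[C@H]1C(C)=C | intermediate
17 | (2Z)-2-methylbut-2-enoic acid (angelic acid) | C/C=C(/C)C(=O)O | starting material
18 | (3aS,4S,5S,6S,7S,7aR)-6-ethenyl-6-methyl-2-oxo-5-(prop-1-en-2-yl)-7-[(triethylsilyl)oxy]octahydro-1-benzofuran-4-yl (2Z)-2-methylbut-2-enoate | C=C[C@]1(C)[C@H](O[Si](CC)(CC)CC)[C@@H]2OC(=O)C[C@H]2[C@@H](OC(=O)/C(C)=C\C)[C@H]1C(C)=C | intermediate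
19 | 3-[(dimethylamino)methyl] derivative of 18 (Mannich base, both C3 epimers) | C=C[C@]1(C)[C@H](O[Si](CC)(CC)CC)[C@@H]2OC(=O)C(CN(C)C)[C@H]2[C@@H](OC(=O)/C(C)=C\C)[C@H]1C(C)=C | intermediate
20 | 3-[(trimethylammonio)methyl] derivative of 18, iodide | C=C[C@]1(C)[C@H](O[Si](CC)(CC)CC)[C@@H]2OC(=O)C(C[N+](C)(C)C)[C@H]2[C@@H](OC(=O)/C(C)=C\C)[C@H]1C(C)=C.[I-] | intermediate
21 | (3aS,4S,5S,6S,7S,7aR)-6-ethenyl-6-methyl-3-methylidene-2-oxo-5-(prop-1-en-2-yl)-7-[(triethylsilyl)oxy]octahydro-1-benzofuran-4-yl (2Z)-2-methylbut-2-enoate | C=C[C@]1(C)[C@H](O[Si](CC)(CC)CC)[C@@H]2OC(=O)C(=C)[C@H]2[C@@H](OC(=O)/C(C)=C\C)[C@H]1C(C)=C | intermediate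
22 | (3aS,4S,5S,6S,7S,7aR)-6-ethenyl-5-(3-hydroxyprop-1-en-2-yl)-6-methyl-3-methylidene-2-oxo-7-[(triethylsilyl)oxy]octahydro-1-benzofuran-4-yl (2Z)-2-methylbut-2-enoate | C=C[C@]1(C)[C@H](O[Si](CC)(CC)CC)[C@@H]2OC(=O)C(=C)[C@H]2[C@@H](OC(=O)/C(C)=C\C)[C@H]1C(=C)CO | intermediate
23 | (3aS,4S,5R,6S,7S,7aR)-6-ethenyl-6-methyl-3-methylidene-2-oxo-5-(3-oxoprop-1-en-2-yl)-7-[(triethylsilyl)oxy]octahydro-1-benzofuran-4-yl (2Z)-2-methylbut-2-enoate | C=C[C@]1(C)[C@H](O[Si](CC)(CC)CC)[C@@H]2OC(=O)C(=C)[C@H]2[C@@H](OC(=O)/C(C)=C\C)[C@H]1C(=C)C=O | intermediate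
24 | (3aS,4S,5R,6S,7S,7aR)-6-ethenyl-7-hydroxy-6-methyl-3-methylidene-2-oxo-5-(3-oxoprop-1-en-2-yl)octahydro-1-benzofuran-4-yl (2Z)-2-methylbut-2-enoate | C=C[C@]1(C)[C@H](O)[C@@H]2OC(=O)C(=C)[C@H]2[C@@H](OC(=O)/C(C)=C\C)[C@H]1C(=C)C=O | target

**Step count and risks**

Total step count: 14. Longest linear sequence: 12 steps (steps 1–3, then 6–14, from but-2-yn-1-ol).

Steps most likely to fail:

Step 8 (carbonyl-ene ring closure). The C5–C6 bond may fail to form, or chloride capture, Prins-type cation pathways or loss of the silyl ether may take over, because C5 is neopentylic and the new ring is trans-fused to the lactone. The fallback sets out from 11 and comes back at 14. Compound 11 is silylated (Et3SiCl, imidazole) to the silyl ether acetal 12, now isolated. SeO2/t-BuOOH oxidises the (E)-methyl group of the 2-methylprop-1-enyl arm to (4R,5R)-4-(1,3-dioxolan-2-yl)-5-[(1S,2S,3E)-2-ethenyl-5-hydroxy-2,4-dimethyl-1-[(triethylsilyl)oxy]pent-3-en-1-yl]oxolan-2-one F1. Appel bromination gives (4R,5R)-5-[(1S,2S,3E)-5-bromo-2-ethenyl-2,4-dimethyl-1-[(triethylsilyl)oxy]pent-3-en-1-yl]-4-(1,3-dioxolan-2-yl)oxolan-2-one F2. Silyl triflate/collidine acetal cleavage gives (2R,3R)-2-[(1S,2S,3E)-5-bromo-2-ethenyl-2,4-dimethyl-1-[(triethylsilyl)oxy]pent-3-en-1-yl]-5-oxooxolane-3-carbaldehyde F3. An intramolecular Nozaki–Hiyama–Kishi allylation (CrCl2, THF, high dilution) then closes C5–C6 through the γ-carbon, transposes the double bond into the isopropenyl group and should give 14; any 6-epimer converges at ketone 15.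

Step 6 (dienylchromium addition). E/Z equilibration of the allylchromium species or weak Felkin–Anh control would erode the configuration of the quaternary C10, which cannot be corrected later. The fallback sets out from 6 and comes back at 11. Bromide 6 is converted (HSiCl3, CuCl, i-Pr2NEt, Et2O) into the geometrically fixed trichloro[(2Z)-3,5-dimethylhexa-2,4-dien-1-yl]silane F4, which is added to aldehyde 9 in DMF at 0 °C. The Lewis-base-activated silicate reacts through a closed chair transition state without metallotropic scrambling and should give 11 stereospecifically.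

Step 11 (angeloylation). Acylation of the axial C6 hydroxyl, shielded by the syn-axial C10 methyl, may be slow, and heating would isomerise the activated acid to the tiglate. The fallback sets out from 16 and comes back at 18. Compound 16 is esterified with 2-[bis(2,2,2-trifluoroethoxy)phosphoryl]propanoic acid (DCC, DMAP) to (3aS,4S,5S,6S,7S,7aR)-6-ethenyl-6-methyl-2-oxo-5-(prop-1-en-2-yl)-7-[(triethylsilyl)oxy]octahydro-1-benzofuran-4-yl 2-[bis(2,2,2-trifluoroethoxy)phosphoryl]propanoate F5. A Still–Gennari olefination (KHMDS, 18-crown-6, THF, −78 °C, acetaldehyde) then builds the (Z)-2-methylbut-2-enoate on the molecule and should give 18.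

Further compounds
F1 | step 8 | (4R,5R)-4-(1,3-dioxolan-2-yl)-5-[(1S,2S,3E)-2-ethenyl-5-hydroxy-2,4-dimethyl-1-[(triethylsilyl)oxy]pent-3-en-1-yl]oxolan-2-one | C=C[C@](/C=C(\C)CO)(C)[C@H](O[Si](CC)(CC)CC)[C@@H]1OC(=O)C[C@H]1C1OCCO1
F2 | step 8 | (4R,5R)-5-[(1S,2S,3E)-5-bromo-2-ethenyl-2,4-dimethyl-1-[(triethylsilyl)oxy]pent-3-en-1-yl]-4-(1,3-dioxolan-2-yl)oxolan-2-one | C=C[C@](/C=C(\C)CBr)(C)[C@H](O[Si](CC)(CC)CC)[C@@H]1OC(=O)C[C@H]1C1OCCO1
F3 | step 8 | (2R,3R)-2-[(1S,2S,3E)-5-bromo-2-ethenyl-2,4-dimethyl-1-[(triethylsilyl)oxy]pent-3-en-1-yl]-5-oxooxolane-3-carbaldehyde | C=C[C@](/C=C(\C)CBr)(C)[C@H](O[Si](CC)(CC)CC)[C@@H]1OC(=O)C[C@H]1C=O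
F4 | step 6 | trichloro[(2Z)-3,5-dimethylhexa-2,4-dien-1-yl]silane | CC(C)=C/C(C)=C\C[Si](Cl)(Cl)Cl
F5 | step 11 | (3aS,4S,5S,6S,7S,7aR)-6-ethenyl-6-methyl-2-oxo-5-(prop-1-en-2-yl)-7-[(triethylsilyl)oxy]octahydro-1-benzofuran-4-yl 2-[bis(2,2,2-trifluoroethoxy)phosphoryl]propanoate | C=C[C@]1(C)[C@H](O[Si](CC)(CC)CC)[C@@H]2OC(=O)C[C@H]2[C@@H](OC(=O)C(C)P(=O)(OCC(F)(F)F)OCC(F)(F)F)[C@H]1C(C)=C
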